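The runs are simulated with constants of no real substance, and the scatter is random.

Each X that has reacted stands as Z or as D (J set aside), so if f is the reacted fraction of the X charge and z the fraction standing as Z, the fraction gone on to D is f − z. Q can be balanced the same way. The south flask slows hard, with X at 24% after 5.00 h and 23% after 6.00 h, although more Q than X was charged, so take G as holding Q tightly as E. Each X reacted then costs one Q in the step and a second as E, and each D costs one more. The bill per X charged is 2f + (f − z) = 3f − z, and, with J set aside, it can grow until it meets the allowance, the Q charged over the X charged, which is 1.52 in larch. In larch that makes Q, though charged in a larger amount than X, the limiting reagent.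

| flask | X | Q | remark | time |
|---|---|---|---|---|
| south | 0.17 M | 0.375 M | run made earlier |  |
| south-east | 0.12 M | 0.375 M | run made earlier |  |
| larch | 0.25 M | 0.380 M |  | 10 h |
| maple | 0.25 M | 0.560 M |  | 10 h |

| run | time / h | X / % | Z / % |
|---|---|---|---|
| south | 1.50 | 45 | 36 |
| south | 3.00 | 31 | 39 |
| south | 5.00 | 24 | 37 |
| south | 6.00 | 23 | 38 |
| south-east | 0.500 | 70 | 28 |
| south-east | 1.00 | 52 | 34 |
| south-east | 2.50 | 28 | 38 |
| south-east | 6.00 | 14 | 30 |

(each reading ± 1.5 percentage points)

1. part of the X that has reacted at the end, larch
2. part of the X that has reacted at the end, maple
3. what raising the concentration of Q from its lowest to its highest value here does to the part of the X that has reacted (changes below 5 percentage points count as none) (it rises / no change / it falls)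

The step from X and the step from Z take one Q each, so z ought to follow f alike in south and south-east, and the readings agree within their scatter: 39% at 69.0% reacted in south, 38% at 72.0% in south-east. Larch and maple are taken to follow the same curve. South's bills, 1.29 at 55.0% reacted and 1.68 at 69.0%, bracket the larch allowance, and joining them gives 63.3%. South-east's 1.78 and 2.28 bracket maple's 2.24, giving 84.9%, so the reacted part rises by 22 percentage points.

The weak link is time, since south's last bill, 1.93, still stood below its allowance of 2.21. The first south-east reading gives a rough rate constant, and with about 3 Q spent per X reacted, the last free Q is reckoned to halve in 1.32 h in larch and 3.21 h in maple, both shorter than 10 h.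

The forecast, reasoning that “Each X reacted then costs about 2 Q”, gives 66% for larch and 86% for maple, slightly higher, with the trend: it rises.

The flask gives 65.2% in larch and 85.0% in maple, and it rises by 20 points.

    G + Z → J (k = 0.0421 /M/min)
    Q + Z → D (k = 0.0318 /M/min)
    Q + G ⇌ E, settled at all times (K = 3900 /M)
    X + Q → G + Z (k = 0.0359 /M/min)

Larch at 10.0 h keeps 1.3% of its Q against 35% of its X. Its bill, with Z at 36.0%, comes to 1.60, above the allowance of 1.52, but it books J and free G as D and E; with these taken out, each J counting 2, it stands at 1.50, and the free Q adds the remaining 0.0191 of the allowance. The step to J makes no difference to the larch answer.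

Larch charged with 0.23 M of Q has an allowance of 0.920, which lies between south-east's bills 0.620 and 1.10, and joining them gives 41.2%. The computed flask gives 43.7%.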